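**Remark on the chemistry:** compound 24 has no stereocentre; the stereocentres of the non-aromatic intermediates are racemic and vanish on aromatization, so no step needs stereocontrol.

Ring labels: A is the guaiacyl ring on the chain of ring B; B is the central ring bridged between its two oxygens; C is the central ring bridged next to its chain; D is the guaiacyl ring on the chain of ring C.

## The problem

Compound 24 is an achiral, methylene-bridged dimer of the bibenzyl gigantol: two guaiacyl rings (A and D) sit at the ends of two CH2CH2 chains, and two resorcinol-type rings (B and C) are joined through one CH2. The dimer is unsymmetrical: in ring B the bridge carbon lies between the C–OH and C–OMe carbons and para to the chain carbon, whereas in ring C it lies between the chain carbon and the C–OMe carbon and para to the C–OH carbon. With no stereocentre to set, the difficulty is regiochemical: each resorcinol ring of the monomer has three C–H positions of similar nucleophilicity, so electrophilic methylenation of the intact monomer gives mixtures of dimers and oligomers. Four phenols and four methyl ethers must be told apart, and the free and methylated oxygens stand in a different relation to the bridge in rings B and C. The product is an electron-rich diarylmethane with four free phenols, open to acid-induced transbenzylation and to oxidation (ring C can form a para-quinone methide), so the phenols should be released last under neutral conditions. The feature that opens the problem is that rings B and C both carry the 1,3-dioxygen pattern of a cyclohexane-1,3-dione. Ring B, bridged on the carbon flanked by the two oxygen-bearing carbons, is the aromatized form of a 2-substituted cyclohexane-1,3-dione mono methyl enol ether; ring C, with bridge carbon, chain and two meta oxygens in the orsellinate arrangement, is the aromatized form of the same dione still carrying the ester carbon of its ring-forming annulation. In such a dione the carbon between the carbonyl groups is the only nucleophilic carbon and the two carbonyl groups are equivalent, so the bridge position and the OH/OMe differentiation of ring B follow from constitution, not from selectivity.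

## Retrosynthesis

**24 from 23.** The three O–benzyl bonds are cut. The benzyl groups mark the three oxygens that must stay unmethylated (rings A, D and the para oxygen of ring C) and leave by neutral hydrogenolysis. The fourth free phenol, on ring B, needs no protection because it is created in the aromatization. The forward reaction must only spare the diarylmethane and the methyl ethers.

**23 from 20 from 19.** No carbon–carbon bond is cut; ring B is taken back to its non-aromatic form. Phenol 23 is the dehydrogenation product of enol ether 20, and 20 is the mono methyl enol ether of dione 19. Methylating one of two phenols that flank the bridge would be statistical; in 19 the two carbonyl groups are equivalent, so only one constitution of 20 exists, and the remaining carbonyl becomes the free phenol. The forward reactions are a 1,3-dione enol etherification and a dehydrogenation at the only α′ position (C6) of 20.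

**19 from 17 and 11.** This is the key cut: the bond between the bridge carbon and C2 of ring B. Cutting the ring C–CH2 bond instead would need an arene nucleophile with three competing positions, whereas C2 of 11 is the only carbon between two carbonyl groups. The C53 skeleton of 19 falls into a C31 aldehyde and a C22 dione. The forward reaction is a condensation of 17 with 11 that must stop at the 1:1 stage, which is secured by reducing the alkylidene dione 18 as it forms.

**17 from 16, 15, 14 and 13.** Functional group changes only: aldehyde from alcohol from ester, then the O–methyl and O–benzyl bonds of ring C. Ring C is recognized as a resorcylate, 13, in which the future bridge carbon is already attached as the ester carbon between the chain carbon and a hydroxylated carbon, so no aromatic substitution is needed. The ester also distinguishes the two phenols: the ortho hydroxyl is chelated, so benzyl goes on the para oxygen (14) and methyl on the ortho oxygen (15).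

**13 and 11 from 9.** Both central rings come from one cyclic keto ester, 9. Dehydrogenation of 9 with the ester kept gives 13; hydrolysis and decarboxylation of 9 through acid 10 give 11. The carbon that is discarded on the way to ring B is the carbon that becomes the bridge on the way to ring C, so one annulation serves both halves.

**9 from 6 and 7.** The ring is built from open-chain precursors by cutting the C1–C6 bond (Michael addition) and the C2–C3 bond (Claisen condensation). The connectivity of enone 6 and malonate 7 places the chain, the two oxygens and the ester around the ring without any choice, through adduct 8.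

**6 from 4 and 5; 4 from 1 and 2.** The enone double bond comes from a Wittig reaction of aldehyde 4 with ylide 5. Aldehyde 4 comes from a Heck arylation of allyl alcohol 2 with aryl bromide 1, through enol 3.

## Roads not taken

**Alternative 1:** The cut is at both aryl–CH2 bonds of the bridge, back to two molecules of gigantol A1 and one carbon from formaldehyde. The forward key step is acid-catalysed hydroxymethylation of A1 to benzylic alcohol A2, ionization to para-quinone methide A3 and capture by a second molecule of A1, which is probably how the compound arises in the plant. A1 is short to make, but its resorcinol ring has three free positions and nothing directs the first carbon to the position between chain and OMe or the second bond to the position between OH and OMe. Six methylene-bis isomers are possible through the resorcinol rings alone, and the products are as nucleophilic as A1, so oligomers follow. In the chosen plan each of the two bridge bonds is made at a carbon that is unique by constitution.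

**Alternative 2:** The cut is at the ring B–CH2 bond, as an sp2–sp3 cross-coupling. The forward key step is a Suzuki–Miyaura coupling of benzylic bromide A4 (from 16) with the ring B boronic ester A5 to give tetrabenzyl ether A6. A5 is a 2,6-dialkoxyarylboron compound and protodeboronates readily; A4 is a 2,4-dialkoxybenzyl bromide that ionizes and alkylates its own ring; both coupling carbons are flanked by two ortho substituents. Ring B would have to be bought aromatic, so its two oxygens would be differentiated by statistical monoalkylation and the boron placed by a separate metalation, while ring C still needs everything that leads to 16. The chosen plan uses no aryl–metal species and gets the oxygen differentiation of ring B from symmetry.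

**Alternative 3:** The cut is at both chains, two-directionally, through the stilbene double bonds. The forward key step is a double Wittig reaction of dialdehyde A7 with the ylide of phosphonium salt A8 to bis-stilbene A9, then one hydrogenation that saturates both alkenes and removes all benzyl groups. The end game is attractive, but A7 still contains the unsymmetrical diarylmethane with its regiochemical problem unsolved, now on rings deactivated by formyl groups. The disconnection removes only the easy atoms (rings A and D). The chosen plan installs the chains first and lets the ring construction solve the bridge.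

Key step: step 10

## Route

Keto ester 9 is divided in roughly equimolar parts between step 4 and step 5.

**Step 1**
Reactants: 1 1-(benzyloxy)-4-bromo-2-methoxybenzene; 2 prop-2-en-1-ol
Product: 4 3-[4-(benzyloxy)-3-methoxyphenyl]propanal, via enol 3 (not isolated)
Conditions: Pd(OAc)2 (3 mol %), Bu4NCl, NaHCO3, DMF, 80 °C
Reagents that add atoms: none
Why: Heck reaction: oxidative addition of 1 to zerovalent palladium, insertion of the alkene of 2 with aryl at the terminal carbon and β-hydride elimination towards the carbinol carbon give enol 3, which tautomerizes to 4; the ligand-free chloride/hydrogencarbonate system is the standard one for making 3-arylpropanals from aryl halides and allyl alcohol.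

**Step 2**
Reactants: 4 3-[4-(benzyloxy)-3-methoxyphenyl]propanal; 5 1-(triphenylphosphoranylidene)propan-2-one
Product: 6 (3E)-6-[4-(benzyloxy)-3-methoxyphenyl]hex-3-en-2-one
Conditions: THF, 65 °C
Reagents that add atoms: none
Why: Wittig olefination with a ketone-stabilized ylide, which gives the E-enone under thermal conditions and is not basic enough to enolize the aldehyde.

**Step 3**
Reactants: 6 (3E)-6-[4-(benzyloxy)-3-methoxyphenyl]hex-3-en-2-one; 7 dimethyl propanedioate
Product: 9 methyl rac-(1R,6S)-6-{2-[4-(benzyloxy)-3-methoxyphenyl]ethyl}-2-hydroxy-4-oxocyclohex-2-ene-1-carboxylate, via Michael adduct 8 (not isolated)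
Conditions: NaOMe (1.1 equiv), MeOH, 65 °C; then 1 M HCl, 0 °C
Reagents that add atoms: none
Why: Michael addition of the malonate anion to the β-carbon of 6 gives 8, whose methyl ketone enolate closes onto one ester group (Claisen condensation) to give the vinylogous acid salt of 9, the classical entry to 5-alkylcyclohexane-1,3-dione-4-carboxylates; the trans relation of ester and chain results from equilibration at the acidic C1 and both centres are erased later.

**Step 4**
Reactants: 9 methyl rac-(1R,6S)-6-{2-[4-(benzyloxy)-3-methoxyphenyl]ethyl}-2-hydroxy-4-oxocyclohex-2-ene-1-carboxylate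
Product: 11 5-{2-[4-(benzyloxy)-3-methoxyphenyl]ethyl}cyclohexane-1,3-dione, via keto acid 10 (not isolated)
Conditions: 2 M NaOH (aq), 100 °C; then HCl to pH 2, 80 °C
Reagents that add atoms: none
Why: Saponification of the β-keto ester and decarboxylation of β-keto acid 10 on acidification, the standard way from such esters to 5-substituted cyclohexane-1,3-diones; aryl benzyl and methyl ethers are inert.

**Step 5**
Reactants: 9 methyl rac-(1R,6S)-6-{2-[4-(benzyloxy)-3-methoxyphenyl]ethyl}-2-hydroxy-4-oxocyclohex-2-ene-1-carboxylate
Product: 13 methyl 2-{2-[4-(benzyloxy)-3-methoxyphenyl]ethyl}-4,6-dihydroxybenzoate, via bromo diketone 12 (not isolated)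
Conditions: Br2 (1.0 equiv), DMF, 0 °C; then 80 °C
Reagents that add atoms: none
Why: Bromination of the dione enol at C3 gives 12 (drawn as the kinetic bromide, which shuttles its bromine to C5 under HBr), and loss of HBr with enolization gives the resorcylate; this is the known bromine-mediated dehydrogenation of such keto esters to 6-alkyl-2,4-dihydroxybenzoates. The enol is far more nucleophilic than ring A, and one equivalent of bromine is used to spare the arenes.

**Step 6**
Reactants: 13 methyl 2-{2-[4-(benzyloxy)-3-methoxyphenyl]ethyl}-4,6-dihydroxybenzoate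
Product: 14 methyl 4-(benzyloxy)-2-{2-[4-(benzyloxy)-3-methoxyphenyl]ethyl}-6-hydroxybenzoate
Conditions: BnBr (1.05 equiv), K2CO3 (1.1 equiv), acetone, 56 °C
Reagents that add atoms: benzyl bromide, BrCc1ccccc1
Why: Williamson etherification; the hydroxyl ortho to the ester is held in a hydrogen bond to the carbonyl and is less acidic and less accessible, so one equivalent of benzyl bromide with a weak base alkylates only the para hydroxyl.

**Step 7**
Reactants: 14 methyl 4-(benzyloxy)-2-{2-[4-(benzyloxy)-3-methoxyphenyl]ethyl}-6-hydroxybenzoate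
Product: 15 methyl 4-(benzyloxy)-2-{2-[4-(benzyloxy)-3-methoxyphenyl]ethyl}-6-methoxybenzoate
Conditions: MeI (3 equiv), K2CO3, DMF, 50 °C
Reagents that add atoms: iodomethane, CI
Why: Williamson methylation of the remaining chelated phenol under more forcing conditions (polar solvent, excess MeI, heat); no other acidic site is present.

**Step 8**
Reactants: 15 methyl 4-(benzyloxy)-2-{2-[4-(benzyloxy)-3-methoxyphenyl]ethyl}-6-methoxybenzoate
Product: 16 [4-(benzyloxy)-2-{2-[4-(benzyloxy)-3-methoxyphenyl]ethyl}-6-methoxyphenyl]methanol
Conditions: LiAlH4, THF, 0 °C to rt; aqueous NaOH work-up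
Reagents that add atoms: none
Why: Hydride reduction of the hindered, electron-rich benzoate to the benzylic alcohol; the basic work-up avoids ionization of the acid-labile 2,4-dialkoxybenzyl alcohol.

**Step 9**
Reactants: 16 [4-(benzyloxy)-2-{2-[4-(benzyloxy)-3-methoxyphenyl]ethyl}-6-methoxyphenyl]methanol
Product: 17 4-(benzyloxy)-2-{2-[4-(benzyloxy)-3-methoxyphenyl]ethyl}-6-methoxybenzaldehyde
Conditions: activated MnO2 (excess), CH2Cl2, rt
Reagents that add atoms: none
Why: MnO2 oxidizes benzylic alcohols selectively, stops at the aldehyde and works under neutral conditions that the electron-rich benzylic system tolerates.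

**Step 10**
Reactants: 17 4-(benzyloxy)-2-{2-[4-(benzyloxy)-3-methoxyphenyl]ethyl}-6-methoxybenzaldehyde; 11 5-{2-[4-(benzyloxy)-3-methoxyphenyl]ethyl}cyclohexane-1,3-dione
Product: 19 2-{[4-(benzyloxy)-2-{2-[4-(benzyloxy)-3-methoxyphenyl]ethyl}-6-methoxyphenyl]methyl}-5-{2-[4-(benzyloxy)-3-methoxyphenyl]ethyl}-3-hydroxycyclohex-2-en-1-one (enol form of the 2-benzyl 1,3-dione, racemic), via alkylidene dione 18 (not isolated)
Conditions: L-proline (20 mol %), Hantzsch ester (diethyl 2,6-dimethyl-1,4-dihydropyridine-3,5-dicarboxylate, 1.2 equiv), CH2Cl2/EtOH, 25 to 40 °C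
Reagents that add atoms: none
Why: Proline condenses with 17 to an iminium ion, the enol of 11 adds through C2, the only carbon flanked by both carbonyl groups, and loss of the catalyst gives alkylidene dione 18 (Knoevenagel condensation); 18 is a strongly electron-poor alkene that accepts a hydride at the benzylidene carbon from the Hantzsch ester, and protonation gives 19 as its enol. The closest known reaction type is the organocatalytic three-component reductive alkylation of cyclic 1,3-diones with aldehydes and a Hantzsch ester, which exists because direct alkylation of such diones gives O-alkyl and dialkyl products. No ring is closed and no stereocentre of consequence is formed: C5 is a stereocentre only in the enol form, the material is racemic, and the centre disappears in step 12. The selectivity needed is 1:1 coupling at carbon: O-alkylation cannot occur in a condensation manifold, 19 has no second C2 hydrogen with which to condense again, and Michael addition of a second molecule of 11 to 18 should be outrun by hydride transfer and is hindered by the chain and the methoxy group ortho to the benzylidene carbon. The electron-rich, di-ortho-substituted aldehyde should condense slowly, but the reduction is irreversible and drains the condensation equilibrium. The step fixes the bridge on the future ring B between its two oxygen-bearing carbons and para to the chain before that ring is aromatic, so arene regiochemistry never arises.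

**Step 11**
Reactants: 19 2-{[4-(benzyloxy)-2-{2-[4-(benzyloxy)-3-methoxyphenyl]ethyl}-6-methoxyphenyl]methyl}-5-{2-[4-(benzyloxy)-3-methoxyphenyl]ethyl}-3-hydroxycyclohex-2-en-1-one
Product: 20 2-{[4-(benzyloxy)-2-{2-[4-(benzyloxy)-3-methoxyphenyl]ethyl}-6-methoxyphenyl]methyl}-5-{2-[4-(benzyloxy)-3-methoxyphenyl]ethyl}-3-methoxycyclohex-2-en-1-one (racemic)
Conditions: MeOH, TsOH·H2O (5 mol %), 3 Å molecular sieves, 50 °C
Reagents that add atoms: methanol, CO
Why: Acid-catalysed enol etherification of a cyclic 1,3-dione; the two carbonyl groups of 19 are equivalent, so only one constitution can form, and the vinylogous ester carbonyl of 20 does not react further.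

**Step 12**
Reactants: 20 2-{[4-(benzyloxy)-2-{2-[4-(benzyloxy)-3-methoxyphenyl]ethyl}-6-methoxyphenyl]methyl}-5-{2-[4-(benzyloxy)-3-methoxyphenyl]ethyl}-3-methoxycyclohex-2-en-1-one
Product: 23 2-{[4-(benzyloxy)-2-{2-[4-(benzyloxy)-3-methoxyphenyl]ethyl}-6-methoxyphenyl]methyl}-5-{2-[4-(benzyloxy)-3-methoxyphenyl]ethyl}-3-methoxyphenol, via selenide 21 (not isolated), via dienone 22 (not isolated)
Conditions: LiN(i-Pr)2 (1.2 equiv), THF, −78 °C; PhSeCl, −78 °C; then 30% H2O2, pyridine, CH2Cl2, 0 °C to rt
Reagents that add atoms: none
Why: Kinetic deprotonation of a 3-alkoxycyclohexenone occurs at the α′ carbon C6; selenenylation trans to the C5 chain gives 21 with selenium syn to the C5 hydrogen, and selenoxide syn-elimination after oxidation gives dienone 22, the keto tautomer of the phenol, which enolizes at once (selenoxide dehydrogenation with aromatization).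

**Step 13**
Reactants: 23 2-{[4-(benzyloxy)-2-{2-[4-(benzyloxy)-3-methoxyphenyl]ethyl}-6-methoxyphenyl]methyl}-5-{2-[4-(benzyloxy)-3-methoxyphenyl]ethyl}-3-methoxyphenol
Product: 24 2-({4-hydroxy-2-[2-(4-hydroxy-3-methoxyphenyl)ethyl]-6-methoxyphenyl}methyl)-5-[2-(4-hydroxy-3-methoxyphenyl)ethyl]-3-methoxyphenol (CNP0079000.0)
Conditions: H2 (1 atm), 10% Pd/C, EtOAc/MeOH, rt
Reagents that add atoms: none
Why: Hydrogenolysis of the three aryl benzyl ethers under neutral conditions; aryl methyl ethers, the diarylmethane and the bibenzyl chains are not cleaved at room temperature and atmospheric pressure.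

## Compound list

1 | 1-(benzyloxy)-4-bromo-2-methoxybenzene | COc1cc(Br)ccc1OCc1ccccc1 | starting material
2 | prop-2-en-1-ol (allyl alcohol) | OCC=C | starting material
3 | 3-[4-(benzyloxy)-3-methoxyphenyl]prop-1-en-1-ol (enol, alkene geometry not defined) | COc1cc(CC=CO)ccc1OCc1ccccc1 | intermediate
4 | 3-[4-(benzyloxy)-3-methoxyphenyl]propanal | COc1cc(CCC=O)ccc1OCc1ccccc1 | intermediate
5 | 1-(triphenylphosphoranylidene)propan-2-one | CC(=O)C=P(c1ccccc1)(c1ccccc1)c1ccccc1 | starting material
6 | (3E)-6-[4-(benzyloxy)-3-methoxyphenyl]hex-3-en-2-one | COc1cc(CC/C=C/C(C)=O)ccc1OCc1ccccc1 | intermediate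
7 | dimethyl propanedioate (dimethyl malonate) | COC(=O)CC(=O)OC | starting material
8 | dimethyl 2-{1-[4-(benzyloxy)-3-methoxyphenyl]-5-oxohexan-3-yl}propanedioate (racemic) | COC(=O)C(C(=O)OC)C(CCc1ccc(OCc2ccccc2)c(OC)c1)CC(C)=O | intermediate
9 | methyl rac-(1R,6S)-6-{2-[4-(benzyloxy)-3-methoxyphenyl]ethyl}-2-hydroxy-4-oxocyclohex-2-ene-1-carboxylate (trans, racemic; one enantiomer drawn) | COC(=O)[C@@H]1[C@@H](CCc2ccc(OCc3ccccc3)c(OC)c2)CC(=O)C=C1O | intermediate
10 | rac-(1R,6S)-6-{2-[4-(benzyloxy)-3-methoxyphenyl]ethyl}-2-hydroxy-4-oxocyclohex-2-ene-1-carboxylic acid (trans, racemic; one enantiomer drawn) | OC(=O)[C@@H]1[C@@H](CCc2ccc(OCc3ccccc3)c(OC)c2)CC(=O)C=C1O | intermediate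
11 | 5-{2-[4-(benzyloxy)-3-methoxyphenyl]ethyl}cyclohexane-1,3-dione | O=C1CC(CCc2ccc(OCc3ccccc3)c(OC)c2)CC(=O)C1 | intermediate
12 | methyl rac-(1R,6S)-3-bromo-6-{2-[4-(benzyloxy)-3-methoxyphenyl]ethyl}-2-hydroxy-4-oxocyclohex-2-ene-1-carboxylate (trans, racemic; one enantiomer drawn) | COC(=O)[C@@H]1[C@@H](CCc2ccc(OCc3ccccc3)c(OC)c2)CC(=O)C(Br)=C1O | intermediate
13 | methyl 2-{2-[4-(benzyloxy)-3-methoxyphenyl]ethyl}-4,6-dihydroxybenzoate | COC(=O)c1c(CCc2ccc(OCc3ccccc3)c(OC)c2)cc(O)cc1O | intermediate
14 | methyl 4-(benzyloxy)-2-{2-[4-(benzyloxy)-3-methoxyphenyl]ethyl}-6-hydroxybenzoate | COC(=O)c1c(CCc2ccc(OCc3ccccc3)c(OC)c2)cc(OCc2ccccc2)cc1O | intermediate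
15 | methyl 4-(benzyloxy)-2-{2-[4-(benzyloxy)-3-methoxyphenyl]ethyl}-6-methoxybenzoate | COC(=O)c1c(CCc2ccc(OCc3ccccc3)c(OC)c2)cc(OCc2ccccc2)cc1OC | intermediate
16 | [4-(benzyloxy)-2-{2-[4-(benzyloxy)-3-methoxyphenyl]ethyl}-6-methoxyphenyl]methanol | OCc1c(CCc2ccc(OCc3ccccc3)c(OC)c2)cc(OCc2ccccc2)cc1OC | intermediate
17 | 4-(benzyloxy)-2-{2-[4-(benzyloxy)-3-methoxyphenyl]ethyl}-6-methoxybenzaldehyde | O=Cc1c(CCc2ccc(OCc3ccccc3)c(OC)c2)cc(OCc2ccccc2)cc1OC | intermediate
18 | 2-{[4-(benzyloxy)-2-{2-[4-(benzyloxy)-3-methoxyphenyl]ethyl}-6-methoxyphenyl]methylidene}-5-{2-[4-(benzyloxy)-3-methoxyphenyl]ethyl}cyclohexane-1,3-dione (racemic) | O=C1CC(CCc2ccc(OCc3ccccc3)c(OC)c2)CC(=O)C1=Cc1c(CCc2ccc(OCc3ccccc3)c(OC)c2)cc(OCc2ccccc2)cc1OC | intermediate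
19 | 2-{[4-(benzyloxy)-2-{2-[4-(benzyloxy)-3-methoxyphenyl]ethyl}-6-methoxyphenyl]methyl}-5-{2-[4-(benzyloxy)-3-methoxyphenyl]ethyl}-3-hydroxycyclohex-2-en-1-one (enol form of the 1,3-dione, racemic) | OC1=C(Cc2c(CCc3ccc(OCc4ccccc4)c(OC)c3)cc(OCc3ccccc3)cc2OC)C(=O)CC(CCc2ccc(OCc3ccccc3)c(OC)c2)C1 | intermediate
20 | 2-{[4-(benzyloxy)-2-{2-[4-(benzyloxy)-3-methoxyphenyl]ethyl}-6-methoxyphenyl]methyl}-5-{2-[4-(benzyloxy)-3-methoxyphenyl]ethyl}-3-methoxycyclohex-2-en-1-one (racemic) | COC1=C(Cc2c(CCc3ccc(OCc4ccccc4)c(OC)c3)cc(OCc3ccccc3)cc2OC)C(=O)CC(CCc2ccc(OCc3ccccc3)c(OC)c2)C1 | intermediate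
21 | rac-(5R,6S)-2-{[4-(benzyloxy)-2-{2-[4-(benzyloxy)-3-methoxyphenyl]ethyl}-6-methoxyphenyl]methyl}-5-{2-[4-(benzyloxy)-3-methoxyphenyl]ethyl}-3-methoxy-6-(phenylselanyl)cyclohex-2-en-1-one (trans, racemic; one enantiomer drawn) | COC1=C(Cc2c(CCc3ccc(OCc4ccccc4)c(OC)c3)cc(OCc3ccccc3)cc2OC)C(=O)[C@@H]([Se]c2ccccc2)[C@H](CCc2ccc(OCc3ccccc3)c(OC)c2)C1 | intermediate
22 | 2-{[4-(benzyloxy)-2-{2-[4-(benzyloxy)-3-methoxyphenyl]ethyl}-6-methoxyphenyl]methyl}-5-{2-[4-(benzyloxy)-3-methoxyphenyl]ethyl}-3-methoxycyclohexa-2,5-dien-1-one | COC1=C(Cc2c(CCc3ccc(OCc4ccccc4)c(OC)c3)cc(OCc3ccccc3)cc2OC)C(=O)C=C(CCc2ccc(OCc3ccccc3)c(OC)c2)C1 | intermediate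
23 | 2-{[4-(benzyloxy)-2-{2-[4-(benzyloxy)-3-methoxyphenyl]ethyl}-6-methoxyphenyl]methyl}-5-{2-[4-(benzyloxy)-3-methoxyphenyl]ethyl}-3-methoxyphenol | COc1cc(CCc2ccc(OCc3ccccc3)c(OC)c2)cc(O)c1Cc1c(CCc2ccc(OCc3ccccc3)c(OC)c2)cc(OCc2ccccc2)cc1OC | intermediate
24 | 2-({4-hydroxy-2-[2-(4-hydroxy-3-methoxyphenyl)ethyl]-6-methoxyphenyl}methyl)-5-[2-(4-hydroxy-3-methoxyphenyl)ethyl]-3-methoxyphenol (CNP0079000.0) | COc1cc(CCc2cc(O)c(Cc3c(CCc4ccc(O)c(OC)c4)cc(O)cc3OC)c(OC)c2)ccc1O | target

## Step count and uncertain steps

Total: 13 steps. Longest linear sequence: 12 steps (1, 2, 3, 5, 6, 7, 8, 9, 10, 11, 12, 13); step 4 is the one-step side branch from 9 to 11.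

**Step 10 (key step).** The most likely failure is slow condensation: the formyl group of 17 is flanked by two ortho substituents and deactivated by two alkoxy donors, so iminium formation and attack by 11 may lag, leaving time for double Michael addition of 11 to 18 or for decomposition of the Hantzsch ester. The fallback makes ring B aromatic first and joins it as an aryllithium; it sets out from 11 (and uses 17) and comes back at 23. Dione 11 is converted with MeOH/TsOH into the enol ether 5-{2-[4-(benzyloxy)-3-methoxyphenyl]ethyl}-3-methoxycyclohex-2-en-1-one F1, which is dehydrogenated as in step 12 to 3-{2-[4-(benzyloxy)-3-methoxyphenyl]ethyl}-5-methoxyphenol F2. The phenol is protected with chloromethyl methyl ether and i-Pr2NEt as 1-(benzyloxy)-2-methoxy-4-{2-[3-methoxy-5-(methoxymethoxy)phenyl]ethyl}benzene F3. Directed ortho-lithiation (n-BuLi, THF, 0 °C) takes place at the carbon between the two oxygen substituents, and addition of 17 gives the carbinol [4-(benzyloxy)-2-{2-[4-(benzyloxy)-3-methoxyphenyl]ethyl}-6-methoxyphenyl][4-{2-[4-(benzyloxy)-3-methoxyphenyl]ethyl}-2-methoxy-6-(methoxymethoxy)phenyl]methanol F4. Ionic hydrogenation (Et3SiH, BF3·OEt2, CH2Cl2, −78 °C) gives the O-methoxymethyl ether of 23 F5, and acidic methanolysis (HCl, MeOH) of the acetal gives 23.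

**Step 12.** The most likely failure is loss of kinetic control in the deprotonation: proton transfer to the γ carbon C4 or to the allylic-benzylic methylene on C2 would send selenium to the wrong carbon, and the electrophilic selenium reagent may also attack the electron-rich rings. The fallback avoids enolate chemistry; it sets out from 19 and comes back at 23. Dione 19 is heated with iodine in methanol, the known oxidative aromatization of cyclohexane-1,3-diones to resorcinol monomethyl ethers, in which the HI formed catalyses enol etherification to 20 and α-iodination with loss of HI completes the aromatization. No new compound is isolated.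

**Step 5.** The most likely failure is misdirected bromine: transfer of bromine from 12 to ring A or to the free positions of the product resorcylate, and cleavage of the ring A benzyl ether by HBr at 80 °C. The fallback is halogen-free and places the formyl carbon by ortho-formylation; it sets out from 11 and comes back at 17, bypassing steps 5 to 9. Dione 11 is etherified with benzyl alcohol and TsOH (toluene, water removal) to 3-(benzyloxy)-5-{2-[4-(benzyloxy)-3-methoxyphenyl]ethyl}cyclohex-2-en-1-one F6, and selenoxide dehydrogenation as in step 12 gives 3-(benzyloxy)-5-{2-[4-(benzyloxy)-3-methoxyphenyl]ethyl}phenol F7. Magnesium-mediated ortho-formylation (MgCl2, Et3N, paraformaldehyde, MeCN, 80 °C) is expected at the ortho position para to the benzyloxy group and gives 4-(benzyloxy)-2-{2-[4-(benzyloxy)-3-methoxyphenyl]ethyl}-6-hydroxybenzaldehyde F8. Methylation (MeI, K2CO3, DMF) gives 17.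

**Step 1.** The most likely failure is slow oxidative addition of the electron-rich aryl bromide, with competing insertion in the opposite sense (branched aldehyde), β-hydride elimination towards the benzylic side (cinnamyl alcohol) and aldol self-condensation of 4 in hot basic DMF. The fallback replaces catalysis by an organolithium; it sets out from 1 and comes back at 4. Bromine–lithium exchange on 1 (n-BuLi, THF, −78 °C) and opening of oxetane with BF3·OEt2 give 3-[4-(benzyloxy)-3-methoxyphenyl]propan-1-ol F9, which is oxidized to 4 with Dess–Martin periodinane.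

## Further compounds

F1 | step 10 | 5-{2-[4-(benzyloxy)-3-methoxyphenyl]ethyl}-3-methoxycyclohex-2-en-1-one (racemic) | COC1=CC(=O)CC(CCc2ccc(OCc3ccccc3)c(OC)c2)C1
F2 | step 10 | 3-{2-[4-(benzyloxy)-3-methoxyphenyl]ethyl}-5-methoxyphenol | COc1cc(O)cc(CCc2ccc(OCc3ccccc3)c(OC)c2)c1
F3 | step 10 | 1-(benzyloxy)-2-methoxy-4-{2-[3-methoxy-5-(methoxymethoxy)phenyl]ethyl}benzene | COCOc1cc(OC)cc(CCc2ccc(OCc3ccccc3)c(OC)c2)c1
F4 | step 10 | [4-(benzyloxy)-2-{2-[4-(benzyloxy)-3-methoxyphenyl]ethyl}-6-methoxyphenyl][4-{2-[4-(benzyloxy)-3-methoxyphenyl]ethyl}-2-methoxy-6-(methoxymethoxy)phenyl]methanol (racemic) | COCOc1cc(CCc2ccc(OCc3ccccc3)c(OC)c2)cc(OC)c1C(O)c1c(CCc2ccc(OCc3ccccc3)c(OC)c2)cc(OCc2ccccc2)cc1OC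
F5 | step 10 | O-methoxymethyl ether of 23: 5-(benzyloxy)-1-{2-[4-(benzyloxy)-3-methoxyphenyl]ethyl}-2-{[4-{2-[4-(benzyloxy)-3-methoxyphenyl]ethyl}-2-methoxy-6-(methoxymethoxy)phenyl]methyl}-3-methoxybenzene | COCOc1cc(CCc2ccc(OCc3ccccc3)c(OC)c2)cc(OC)c1Cc1c(CCc2ccc(OCc3ccccc3)c(OC)c2)cc(OCc2ccccc2)cc1OC
F0 | step 12 | none | none
F6 | step 5 | 3-(benzyloxy)-5-{2-[4-(benzyloxy)-3-methoxyphenyl]ethyl}cyclohex-2-en-1-one (racemic) | O=C1C=C(OCc2ccccc2)CC(CCc2ccc(OCc3ccccc3)c(OC)c2)C1
F7 | step 5 | 3-(benzyloxy)-5-{2-[4-(benzyloxy)-3-methoxyphenyl]ethyl}phenol | Oc1cc(OCc2ccccc2)cc(CCc2ccc(OCc3ccccc3)c(OC)c2)c1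
F8 | step 5 | 4-(benzyloxy)-2-{2-[4-(benzyloxy)-3-methoxyphenyl]ethyl}-6-hydroxybenzaldehyde | O=Cc1c(CCc2ccc(OCc3ccccc3)c(OC)c2)cc(OCc2ccccc2)cc1O
F9 | step 1 | 3-[4-(benzyloxy)-3-methoxyphenyl]propan-1-ol | COc1cc(CCCO)ccc1OCc1ccccc1
A1 | alternative 1 | 3-[2-(4-hydroxy-3-methoxyphenyl)ethyl]-5-methoxyphenol (gigantol) | COc1cc(O)cc(CCc2ccc(O)c(OC)c2)c1
A2 | alternative 1 | 4-(hydroxymethyl)-3-[2-(4-hydroxy-3-methoxyphenyl)ethyl]-5-methoxyphenol | COc1cc(O)cc(CCc2ccc(O)c(OC)c2)c1CO
A3 | alternative 1 | 3-[2-(4-hydroxy-3-methoxyphenyl)ethyl]-5-methoxy-4-methylidenecyclohexa-2,5-dien-1-one | C=C1C(OC)=CC(=O)C=C1CCc1ccc(O)c(OC)c1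
A4 | alternative 2 | 5-(benzyloxy)-1-{2-[4-(benzyloxy)-3-methoxyphenyl]ethyl}-2-(bromomethyl)-3-methoxybenzene | BrCc1c(CCc2ccc(OCc3ccccc3)c(OC)c2)cc(OCc2ccccc2)cc1OC
A5 | alternative 2 | 2-[2-(benzyloxy)-4-{2-[4-(benzyloxy)-3-methoxyphenyl]ethyl}-6-methoxyphenyl]-4,4,5,5-tetramethyl-1,3,2-dioxaborolane | COc1cc(CCc2ccc(OCc3ccccc3)c(OC)c2)cc(OCc2ccccc2)c1B1OC(C)(C)C(C)(C)O1
A6 | alternative 2 | O-benzyl ether of 23 (tetrabenzyl ether of 24) | COc1cc(CCc2ccc(OCc3ccccc3)c(OC)c2)cc(OCc2ccccc2)c1Cc1c(CCc2ccc(OCc3ccccc3)c(OC)c2)cc(OCc2ccccc2)cc1OC
A7 | alternative 3 | 3-(benzyloxy)-4-{[4-(benzyloxy)-2-formyl-6-methoxyphenyl]methyl}-5-methoxybenzaldehyde | COc1cc(C=O)cc(OCc2ccccc2)c1Cc1c(C=O)cc(OCc2ccccc2)cc1OC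
A8 | alternative 3 | {[4-(benzyloxy)-3-methoxyphenyl]methyl}triphenylphosphonium chloride | COc1cc(C[P+](c2ccccc2)(c2ccccc2)c2ccccc2)ccc1OCc1ccccc1.[Cl-]
A9 | alternative 3 | bis-stilbene from A7 and two equivalents of the ylide of A8 (mixture of alkene isomers) | COc1cc(C=Cc2ccc(OCc3ccccc3)c(OC)c2)cc(OCc2ccccc2)c1Cc1c(C=Cc2ccc(OCc3ccccc3)c(OC)c2)cc(OCc2ccccc2)cc1OC
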